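**Strategy.** The C7–C8(Me)–C8′(Me)–C7′ chain of the target is a meso-type (erythro) 2,3-dimethylbutane-1,4-diyl unit; the molecule is chiral only because ring A (guaiacyl) and ring B (syringyl) differ. The route therefore desymmetrises cis-2,3-dimethylsuccinic anhydride. A rhodium-catalysed enantioselective aryl transfer from 4-benzyloxy-3-methoxyphenylzinc triflate opens the meso anhydride, forming the bond between the ring A ipso carbon and C7 (at the ketone level) and fixing the absolute configuration at C8 and C8′ in one operation. The acid terminus, relayed through a γ-lactone, then accepts the ring B aryllithium, and one hydrogenolysis removes both benzylic oxygens and both benzyl ethers.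

Key step: step 3

The route is written for the enantiomer of the phosphoramidite ligand that directs the aryl group to the carbonyl bonded to the (S)-configured carbon of anhydride 2; one calibration run settles the choice.

**Step 1**
Reactants: 1 meso-2,3-dimethylsuccinic acid
Product: 2 cis-2,3-dimethylsuccinic anhydride, (3R,4S)-3,4-dimethyloxolane-2,5-dione
Conditions: AcCl (neat), reflux; evaporation
Reagents that add atoms: none
Why: Cyclodehydration of a 1,4-diacid to the five-membered anhydride through the mixed anhydride under non-basic conditions, so the cis (meso) relationship of the two methyl-bearing carbons should be carried over unchanged.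

**Step 2**
Reactants: 3 4-bromo-2-methoxyphenol
Product: 4 1-(benzyloxy)-4-bromo-2-methoxybenzene
Conditions: BnBr, K2CO3, DMF, rt
Reagents that add atoms: benzyl bromide, BrCc1ccccc1
Why: Williamson ether synthesis; the phenoxide should be O-benzylated cleanly, giving a protecting group that tolerates organolithium and organozinc chemistry and leaves in the final hydrogenolysis.

**Step 3**
Reactants: 4 1-(benzyloxy)-4-bromo-2-methoxybenzene; 2 cis-2,3-dimethylsuccinic anhydride
Product: 7 (2R,3S)-4-[4-(benzyloxy)-3-methoxyphenyl]-2,3-dimethyl-4-oxobutanoic acid, via aryllithium 5 (not isolated), via arylzinc triflate 6 (not isolated)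
Conditions: 4, n-BuLi, THF, −78 °C; Zn(OTf)2, −78 °C to rt; then 2, [Rh(cod)Cl]2 (cat.), TADDOL-PNMe2 phosphoramidite (cat., whichever enantiomer gives the 2R,3S keto acid), THF/DMF, 50 °C; 1 M HCl work-up
Reagents that add atoms: none
Why: Monovalent rhodium carrying the chiral phosphoramidite should insert into one of the two enantiotopic acyl C–O bonds of meso anhydride 2 to give a trivalent acylrhodium carboxylate; transmetalation from arylzinc triflate 6 and reductive elimination then form the bond between the ring A ipso carbon and C7 and release the zinc carboxylate of 7. The closest known reaction type is the rhodium-catalysed enantioselective desymmetrising cross-coupling of cyclic meso anhydrides with organozinc reagents made in the flask, a Negishi-type acylation. No ring is closed; the anhydride ring is opened. No new stereocentre is created: the two cis methyl-bearing carbons C8 and C8′ already present are told apart, the chiral ligand on rhodium deciding which carbonyl is arylated and hence the absolute configuration (2R,3S), while the erythro relationship is inherited from the meso substrate. The step needs enantiotopic-group selection, mono-addition and no epimerisation next to the new ketone. These are secured by the mirror symmetry of 2, by the near-neutral arylzinc, which neither enolises nor attacks the aryl ketone product, and by the carboxylate leaving group, which stays bound as its zinc salt.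

**Step 4**
Reactants: 7 (2R,3S)-4-[4-(benzyloxy)-3-methoxyphenyl]-2,3-dimethyl-4-oxobutanoic acid
Product: 9 (3R,4S)-5-[4-(benzyloxy)-3-methoxyphenyl]-3,4-dimethyloxolan-2-one (mixture of C5 epimers), via hydroxy acid 8 (not isolated)
Conditions: NaBH4, MeOH, 0 °C; then 1 M HCl; TsOH (cat.), CH2Cl2, rt
Reagents that add atoms: none
Why: Borohydride reduction of the aryl ketone followed by acid-promoted lactonisation of the γ-hydroxy acid should mask the ketone and activate the acid terminus at once; the new carbinol centre is not controlled and is removed in step 7.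

**Step 5**
Reactants: 10 4-bromo-2,6-dimethoxyphenol
Product: 11 2-(benzyloxy)-5-bromo-1,3-dimethoxybenzene
Conditions: BnBr, K2CO3, DMF, 60 °C
Reagents that add atoms: benzyl bromide, BrCc1ccccc1
Why: Williamson ether synthesis on the flanked phenoxide, which should proceed with gentle heating in a polar aprotic solvent.

**Step 6**
Reactants: 11 2-(benzyloxy)-5-bromo-1,3-dimethoxybenzene; 9 (3R,4S)-5-[4-(benzyloxy)-3-methoxyphenyl]-3,4-dimethyloxolan-2-one
Product: 13 (2R,3S)-4-[4-(benzyloxy)-3-methoxyphenyl]-1-[4-(benzyloxy)-3,5-dimethoxyphenyl]-4-hydroxy-2,3-dimethylbutan-1-one (mixture of C4 epimers; ring–chain tautomer of the cyclic hemiketal), via aryllithium 12 (not isolated)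
Conditions: 11, n-BuLi, THF, −78 °C; then 9, THF, −78 °C; AcOH quench at −78 °C
Reagents that add atoms: none
Why: Nucleophilic acyl addition of an aryllithium to a γ-lactone should stop at the lithium hemiketal at −78 °C, so one aryl group enters, and addition should outpace enolisation so that the methyl-bearing carbon next to the carbonyl keeps its configuration.

**Step 7**
Reactants: 13 (2R,3S)-4-[4-(benzyloxy)-3-methoxyphenyl]-1-[4-(benzyloxy)-3,5-dimethoxyphenyl]-4-hydroxy-2,3-dimethylbutan-1-one
Product: 15 4-[(2S,3R)-4-(4-hydroxy-3-methoxyphenyl)-2,3-dimethylbutyl]-2,6-dimethoxyphenol, via diphenol hydroxy ketone 14 (not isolated)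
Conditions: H2 (4 atm), Pd/C, EtOAc/AcOH, 40 °C
Reagents that add atoms: none
Why: Catalytic hydrogenolysis should cleave both O-benzyl ethers and then reduce the benzylic alcohol and the aryl ketone (through its alcohol), both activated by para-hydroxy groups, to CH2, while the two methyl-bearing stereocentres, which are not benzylic, should stay untouched.

**Compound list**

1 | meso-2,3-dimethylsuccinic acid, (2R,3S)-2,3-dimethylbutanedioic acid | OC(=O)[C@@H](C)[C@@H](C)C(O)=O | starting material
2 | cis-2,3-dimethylsuccinic anhydride, (3R,4S)-3,4-dimethyloxolane-2,5-dione | O=C1[C@@H](C)[C@@H](C)C(=O)O1 | intermediate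
3 | 4-bromo-2-methoxyphenol | COc1cc(Br)ccc1O | starting material
4 | 1-(benzyloxy)-4-bromo-2-methoxybenzene | COc1cc(Br)ccc1OCc1ccccc1 | intermediate
5 | [4-(benzyloxy)-3-methoxyphenyl]lithium | [Li]c1ccc(OCc2ccccc2)c(OC)c1 | intermediate
6 | [4-(benzyloxy)-3-methoxyphenyl]zinc trifluoromethanesulfonate | FC(F)(F)S(=O)(=O)O[Zn]c1ccc(OCc2ccccc2)c(OC)c1 | intermediate
7 | (2R,3S)-4-[4-(benzyloxy)-3-methoxyphenyl]-2,3-dimethyl-4-oxobutanoic acid | COc1cc(C(=O)[C@@H](C)[C@@H](C)C(O)=O)ccc1OCc1ccccc1 | intermediate
8 | (2R,3S)-4-[4-(benzyloxy)-3-methoxyphenyl]-4-hydroxy-2,3-dimethylbutanoic acid (C4 epimers) | COc1cc(C(O)[C@@H](C)[C@@H](C)C(O)=O)ccc1OCc1ccccc1 | intermediate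
9 | (3R,4S)-5-[4-(benzyloxy)-3-methoxyphenyl]-3,4-dimethyloxolan-2-one (C5 epimers) | COc1cc(C2[C@@H](C)[C@@H](C)C(=O)O2)ccc1OCc1ccccc1 | intermediate
10 | 4-bromo-2,6-dimethoxyphenol | COc1cc(Br)cc(OC)c1O | starting material
11 | 2-(benzyloxy)-5-bromo-1,3-dimethoxybenzene | COc1cc(Br)cc(OC)c1OCc1ccccc1 | intermediate
12 | [4-(benzyloxy)-3,5-dimethoxyphenyl]lithium | [Li]c1cc(OC)c(OCc2ccccc2)c(OC)c1 | intermediate
13 | (2R,3S)-4-[4-(benzyloxy)-3-methoxyphenyl]-1-[4-(benzyloxy)-3,5-dimethoxyphenyl]-4-hydroxy-2,3-dimethylbutan-1-one (C4 epimers) | COc1cc(C(O)[C@@H](C)[C@@H](C)C(=O)c2cc(OC)c(OCc3ccccc3)c(OC)c2)ccc1OCc1ccccc1 | intermediate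
14 | (2R,3S)-4-hydroxy-1-(4-hydroxy-3,5-dimethoxyphenyl)-4-(4-hydroxy-3-methoxyphenyl)-2,3-dimethylbutan-1-one (C4 epimers) | COc1cc(C(O)[C@@H](C)[C@@H](C)C(=O)c2cc(OC)c(O)c(OC)c2)ccc1O | intermediate
15 | 4-[(2S,3R)-4-(4-hydroxy-3-methoxyphenyl)-2,3-dimethylbutyl]-2,6-dimethoxyphenol | COc1cc(C[C@@H](C)[C@@H](C)Cc2cc(OC)c(O)c(OC)c2)ccc1O | target

**Step count.** Total: 7 steps. Longest linear sequence: 5 steps (steps 1, 3, 4, 6, 7).

**Steps most likely to fail**

Step 3. The catalyst may discriminate poorly between the two enantiotopic carbonyl groups, or transmetalation from the electron-rich arylzinc may be slow, so that the keto acid forms with low enantiomeric purity or not at all. The fallback sets out from compound 2 and comes back at compound 9. Methanolysis of 2 mediated by a cinchona alkaloid (quinidine or its pseudo-enantiomer quinine, whichever opens the carbonyl bonded to the (R)-carbon; MeOH, toluene, −55 °C) would give the half-ester (2S,3R)-4-methoxy-2,3-dimethyl-4-oxobutanoic acid F1. (COCl)2 with catalytic DMF would give the acid chloride methyl (2R,3S)-4-chloro-2,3-dimethyl-4-oxobutanoate F2. Negishi acylation of F2 with arylzinc triflate 6 under zerovalent palladium catalysis, Pd(PPh3)4 in THF, would form the same aryl–carbonyl bond and give the keto ester methyl (2R,3S)-4-[4-(benzyloxy)-3-methoxyphenyl]-2,3-dimethyl-4-oxobutanoate F3. NaBH4 in MeOH would give the hydroxy ester methyl (2R,3S)-4-[4-(benzyloxy)-3-methoxyphenyl]-4-hydroxy-2,3-dimethylbutanoate F4, which on treatment with catalytic TsOH would lactonise with loss of methanol to compound 9.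

Step 7. The methyl-bearing carbon next to the ketone may lose its configuration through enolisation or enol ether formation before the carbonyl is reduced, or the electron-rich aryl ketone may be deoxygenated incompletely. The fallback sets out from compound 13 and comes back at compound 15. Ionic reduction of the hemiketal form of 13 with Et3SiH and BF3·OEt2 in CH2Cl2 at −78 °C would remove the carbonyl oxygen through the oxocarbenium ion and give the tetrahydrofuran (3S,4R)-2-[4-(benzyloxy)-3-methoxyphenyl]-5-[4-(benzyloxy)-3,5-dimethoxyphenyl]-3,4-dimethyloxolane F5 (configuration at C2 and C5 of no consequence). Hydrogenolysis of F5 (H2, Pd/C, AcOH, cat. HClO4) would then cleave both benzylic ring C–O bonds and both benzyl ethers to give compound 15.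

Step 6. The basic aryllithium may enolise the lactone, with loss of configuration at C3, or a second aryl group may add to the ketone once it is released. The fallback sets out from compound 9 and comes back at compound 15. Reduction of 9 with i-Bu2AlH in CH2Cl2 at −78 °C would give the lactol (3R,4S)-5-[4-(benzyloxy)-3-methoxyphenyl]-3,4-dimethyloxolan-2-ol F6. Its aldehyde form would take up aryllithium 12 (excess, THF, −78 to 0 °C) faster than it enolises and give the diol (2S,3R)-1-[4-(benzyloxy)-3-methoxyphenyl]-4-[4-(benzyloxy)-3,5-dimethoxyphenyl]-2,3-dimethylbutane-1,4-diol F7. Hydrogenolysis of F7 (H2, Pd/C, EtOAc/AcOH) would remove both benzylic hydroxyl groups and both benzyl ethers to give compound 15.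

**Further compounds**

F1 | step 3 | (2S,3R)-4-methoxy-2,3-dimethyl-4-oxobutanoic acid | OC(=O)[C@@H](C)[C@@H](C)C(=O)OC
F2 | step 3 | methyl (2R,3S)-4-chloro-2,3-dimethyl-4-oxobutanoate | ClC(=O)[C@@H](C)[C@@H](C)C(=O)OC
F3 | step 3 | methyl (2R,3S)-4-[4-(benzyloxy)-3-methoxyphenyl]-2,3-dimethyl-4-oxobutanoate | COc1cc(C(=O)[C@@H](C)[C@@H](C)C(=O)OC)ccc1OCc1ccccc1
F4 | step 3 | methyl (2R,3S)-4-[4-(benzyloxy)-3-methoxyphenyl]-4-hydroxy-2,3-dimethylbutanoate (C4 epimers) | COc1cc(C(O)[C@@H](C)[C@@H](C)C(=O)OC)ccc1OCc1ccccc1
F5 | step 7 | (3S,4R)-2-[4-(benzyloxy)-3-methoxyphenyl]-5-[4-(benzyloxy)-3,5-dimethoxyphenyl]-3,4-dimethyloxolane (C2 and C5 epimers) | COc1cc(C2[C@@H](C)[C@@H](C)C(c3cc(OC)c(OCc4ccccc4)c(OC)c3)O2)ccc1OCc1ccccc1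
F6 | step 6 | (3R,4S)-5-[4-(benzyloxy)-3-methoxyphenyl]-3,4-dimethyloxolan-2-ol (C2 and C5 epimers) | COc1cc(C2[C@@H](C)[C@@H](C)C(O)O2)ccc1OCc1ccccc1
F7 | step 6 | (2S,3R)-1-[4-(benzyloxy)-3-methoxyphenyl]-4-[4-(benzyloxy)-3,5-dimethoxyphenyl]-2,3-dimethylbutane-1,4-diol (C1 and C4 epimers) | COc1cc(C(O)[C@@H](C)[C@@H](C)C(O)c2cc(OC)c(OCc3ccccc3)c(OC)c2)ccc1OCc1ccccc1
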